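The target in the east flask read 13% at 2.50 h and 14% at 30.0 h, and I had to choose what to do with that flask for the next 10 h.

| flask | starting material | second substrate | capture agent | free catalyst | temperature | remark | time |
|---|---|---|---|---|---|---|---|
| east | 1 M | 1 equiv | 0.30 M | 2.5 mol% | 80 °C | the very flask that is asked about, followed so far |  |
| west | 1 M | 1 equiv | 0.30 M | 5 mol% | 86 °C | run made earlier |  |
| flask | 1.0 M | 1.00 equiv | 0.300 M | 2.5 mol% | 80 °C |  | 30 h |

east run (percent of the starting material charged)

| time / h | target / % | starting material / % |
|---|---|---|
| 2.50 | 13 | 90 |
| 4.00 | 14 | 86 |
| 6.00 | 12 | 84 |
| 8.00 | 14 | 86 |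
| 12.0 | 11 | 91 |
| 20.0 | 14 | 86 |
| 30.0 | 14 | 85 |

west run (percent of the starting material charged)

| time / min | target / % | starting material / % |
|---|---|---|
| 10.0 | 2 | 92 |
| 15.0 | 7 | 91 |
| 25.0 | 12 | 85 |
| 40.0 | 22 | 84 |
| 50.0 | 20 | 77 |
| 80.0 | 23 | 74 |
| 120 | 31 | 69 |

(standard deviation of a reading: 2 percentage points)

- ochre: at 30 h add free catalyst, 100% of the amount charged, then wait 10 h
- red: at 30 h take out 90% of the target then present, then wait 10 h
- teal: change nothing and wait 10 h more
- amber: at 30 h raise the temperature by 15 K, then wait 10 h

- removed target is counted in
- the analysis behind the earlier runs scatters by 2 percentage points, standard deviation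
- additions bring no volume worth counting

1. target, in percent of the starting material first charged, at 30 h
2. the option that brings most further target ("none" if no option brings more than 2 percentage points) (ochre / red / teal / amber / none)
3. target present, with what was taken out counted in, in percent of the starting material first charged, after teal
4. target present, with what was taken out counted in, in percent of the starting material first charged, after amber

The two east readings differ by 1 percentage point, less than the scatter of one reading, so I averaged the east target readings and took the mean as my value for now:

plateau = 13.1%

The east flask still read 85% of starting material, far more than the target made, so lack of starting material had not stopped it. The west flask, with twice the catalyst at 86 °C, read 31% at its last point, more than the east plateau, so I took a balance between target and starting material to be unlikely for the east level, although the two flasks differ in temperature as well as in catalyst. I therefore counted turnovers: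

east: 13.1% / 2.5 mol% = 5.26

west, last reading: 31% / 5 mol% = 6.20

This count, the target made per catalyst charged before the round stops, is the turnover number. The hotter west reading gave a somewhat larger count, by 0.940, but it is a single scattered reading from a flask that differs in two settings, so I carried the east count forward as a reading.

That made the decision. Teal, red and amber add no catalyst, so I booked no gain for them and expected 13.1% after teal and after amber. Ochre adds a fresh charge, and I reckoned its gain with the east count:

gain = 5.26 × 100% × 2.5 mol% = 13 points

This is well above the margin of 2 points, and less than the starting material still there, so I chose ochre.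

The forecast gave 13.3% (12.3% to 14.3%) for now, 13.4% after teal, 13.6% after amber and ochre as best, holding that “the catalyst has most likely died”.

The flask gave 13.1% at 30 h, which is 5.24 turnovers, then 13.1% after teal and 13.1% after amber. Red brought 0 points and ochre 14 points, so ochre was best.

    starting material + free catalyst ⇌ catalyst intermediate A (K = 51.0 /M, k = 17.0 /M/h, Ea = 77.0 kJ/mol, ΔH = 1.00 kJ/mol)
    catalyst intermediate A → free catalyst + target (k = 9.60 /h, Ea = 105 kJ/mol)
    second substrate + free catalyst ⇌ catalyst intermediate B (K = 2.30 /M, k = 26.0 /M/h, Ea = 54.0 kJ/mol, ΔH = −78.0 kJ/mol)
    catalyst intermediate B → free catalyst + second product (k = 18.0 /h, Ea = 96.0 kJ/mol)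
    catalyst intermediate B + capture agent → trapped intermediate (k = 14.0 /M/h, Ea = 90.0 kJ/mol)
    (constants at 80 °C)

In this flask at 30.0 h, free catalyst stood at 0% and trapped intermediate at 100% of the catalyst charged. For a neighbouring flask charged with 10 mol% of free catalyst, I reckoned with the same count: 5.26 × 10 mol% = 52.6%. That neighbour gave 61.0%, more than the count, which is 6.10 turnovers against 5.26. At 30.0 h its trapped intermediate stood at >99.9% of its catalyst, its capture agent at 66.7% of its own charge, and its starting material at 39%.

(The runs come from a simulation on assumed constants; noise was put on by code.)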